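Count what the impurity takes from the enzyme before you reckon any rate.

solid substrate 0.10 M; enzyme 0.1 mol%; impurity 39 µM

    enzyme + impurity → spent catalyst (k1 = 3.56 × 10⁵ L mol⁻¹ h⁻¹)
    starting material + enzyme → product + enzyme, rate k2*[starting material]^3*[enzyme]/(1 + ([starting material]/Kh2)^3) (Kh2 = 0.0973 M, k2 = 1.39 × 10⁵ L³ mol⁻³ h⁻¹)
    solid substrate ⇌ starting material, rate k3*(cs3 - [starting material]) while solid is left; crystals form when [starting material] > cs3 (cs3 = 0.063 M, k3 = 0.0788 h⁻¹)

1. the form that holds most of the catalyst when 50% of the solid substrate are converted (what has only dissolved counts as not reacted) (spent catalyst / enzyme)
2. its share of the catalyst then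

- solid, in amounts per volume of the solution: solid substrate
- at the start none of the solid substrate is in solution
- what has only dissolved of solid substrate counts as not reacted
- charge of solid substrate (flask): 0.10 M

I wrote C for the enzyme charged, 100 µM, and Y for the impurity charged, 39 µM, the smaller of the two and so the limiting reagent of the poisoning step. One impurity spends one enzyme, which gave me the quantity I carried, the surviving enzyme E, the enzyme charge minus the impurity charge:

E = C − Y = 61.0 µM

For the rate I began at its most generous, with C working at its full charge in a solution at the solubility 0.063 M, the level up to which the solid feeds the solution:

rate before any slowing = 0.00348 M h⁻¹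

The denominator of the rate law slowed this by a factor:

0.787, leaving 0.00273 M h⁻¹

The target needs 0.0500 M of product, so my first answer for the time was at least 18.3 h. Meanwhile the enzyme stayed at E or above, so the lifetime of the impurity, 1/(k1 E), was at most 0.0460 h, far shorter than that time. The first answer therefore rested on the enzyme charged and not on the enzyme that survived, and I went round again with E in place of C, a second slowing by the share E/C:

share of enzyme = 61.0%, form holding most: enzyme

Both slowings together came to 0.480, giving a ceiling of 0.00167 M h⁻¹ for E in a solution at the solubility, and so a time of at least 30.0 h, still far longer than the impurity's lifetime.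

The forecast named enzyme at 61%, saying of the enzyme that the impurity “titrates it irreversibly”.

The flask gave enzyme at 61.0% of the catalyst, with the target reached at 67.0 h, later than my bound. The impurity stood at 0% of its charge after 1.50 h, and the enzyme still stood at 61.0% of the catalyst charged after 150 h. For the flask with twice the enzyme, taking the impurity as unchanged, E came to 161 µM, which is 2.64 times the 61.0 µM of the first flask, whereas the rate rose by less than that, by the factor 1.71.

The constants used here are made up; the flask was simulated.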